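(The earlier runs and the new flask were generated by integration from invented constants, and the scatter is random.)

The ratio to watch is Pdt over the Sbt charged, a fraction of the charge that the three runs so far bring to nearly the same level.

| flask | Sbt | Ptn | time |
|---|---|---|---|
| gamma | 80.0 mM | 160 mM |  |
| zeta | 32.0 mM | 112 mM |  |
| theta | 120 mM | 160 mM |  |
| beta | 240 mM | 480 mM | 81 min |

| run | time / min | [Pdt] / mM |
|---|---|---|
| gamma run | 10 | 8.70 |
| gamma run | 20 | 15.15 |
| gamma run | 30 | 19.25 |
| gamma run | 40 | 22.54 |
| gamma run | 51 | 25.15 |
| gamma run | 61 | 26.17 |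
| gamma run | 71 | 27.29 |
| gamma run | 81 | 27.92 |
| zeta run | 10 | 2.89 |
| zeta run | 20 | 4.59 |
| zeta run | 30 | 6.13 |
| zeta run | 40 | 7.45 |
| zeta run | 51 | 8.39 |
| zeta run | 61 | 9.11 |
| zeta run | 71 | 9.79 |
| zeta run | 81 | 10.29 |
| theta run | 10 | 13.12 |
| theta run | 20 | 21.98 |
| theta run | 30 | 27.93 |
| theta run | 40 | 32.36 |
| theta run | 51 | 35.77 |
| theta run | 61 | 37.82 |
| theta run | 71 | 39.26 |
| theta run | 81 | 40.05 |

(each reading ± 0.2 mM)

- Overall: Sbt + Ptn -> Pdt.
- Constant volume, constant temperature.
- An order is taken over about fifteen percent of the charge, up and down.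

1. reaction order in [Sbt] at the outset, round the charge of the gamma run, defined at two percent of the Sbt turned into Pdt (one fixed amount of Pdt, the same in the runs compared)
2. reaction order in [Ptn] at the outset, round the charge of the gamma run, defined at two percent of the Sbt turned into Pdt
3. Pdt in the beta run at 81 min, as a share of the Sbt charged

In its first 10 min the gamma run turns 10.9% of its Sbt charge and the theta run, on the same Ptn charge, 10.9%, so the order in Sbt reads about 1.01.

Fold this opening share with Ptn charge and time into N, the number of Sbt charges that the opening pace of gamma, scaled in proportion to the Ptn charge, would turn by a given time (a Damköhler number). Gamma reaches N = 0.881 at 81 min. The zeta run at 81 min has the N of gamma at 56.7 min, and its 32.2% lies between gamma's 31.4% at 51 min and 32.7% at 61 min, so the proportion holds.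

Gamma's last 10.0 min add 0.0724 of its opening gain, so the crossing, where Pdt stops gaining, lies just above that N. Half that last gain again puts the top at 35.3%.

One number is not quite enough: theta, at gamma's N, reads 33.4% against 34.9%, on 1.33 Ptn per Sbt against 2.00. Beta has gamma's ratio and N = 2.64, higher than gamma's 0.881, past the last gamma reading. This reckoning supposes that the share stays flat beyond the crossing, which the gamma readings do not show, and on that supposition sets beta near 35.3%.

The forecast gives 0.97, 0.85 and, higher than this reckoning, 36.5%: “If rate and decay both scale with Ptn, the plateau fraction stays fixed.”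

Beta gives 38.5%, 3.2 percentage points above the reckoned top, and the orders in Sbt and Ptn come out at 1.0 and 1.0.

    Sbt + Ptn → Pdt (0.08160 M⁻¹ min⁻¹)
    Pdt + Ptn → Ofp (0.05490 M⁻¹ min⁻¹)
    Pdt → G (0.002070 min⁻¹)
    Ptn → Q (0.005556 min⁻¹)

Beta's N stands 3.00 times gamma's, and its share at 81 min stands 1.10 times gamma's 34.9%.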